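If each X takes one J, the J side of a flask can be booked like a charge.

| flask | Z | J | X | time |
|---|---|---|---|---|
| ash | 0.0500 M | 0.0500 M |  |  |
| larch | 0.0500 M | 0.0750 M |  |  |
| cedar | 0.0500 M | 0.0500 M | 0.0150 M |  |
| maple | 0.0750 M | 0.0500 M |  |  |
| birch | 0.0300 M | 0.0300 M |  | 8.9 min |

- ash run (time / min: [X] / M): 0.36: 0.0011; 0.68: 0.0034; 1.3: 0.0095; 2.5: 0.0196; 4.7: 0.0310; 8.9: 0.0377
- larch run (time / min: [X] / M): 0.36: 0.0013; 0.68: 0.0043; 1.3: 0.0116; 2.5: 0.0228; 4.7: 0.0348; 8.9: 0.0442
- cedar run (time / min: [X] / M): 0.36: 0.0163; 0.68: 0.0188; 1.3: 0.0248; 2.5: 0.0354; 4.7: 0.0465; 8.9: 0.0525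
- maple run (time / min: [X] / M): 0.36: 0.0015; 0.68: 0.0060; 1.3: 0.0139; 2.5: 0.0277; 4.7: 0.0403; 8.9: 0.0428

(scatter of a reading: 3 × 10⁻⁴ M)

- the exponent of [Z] in the starting rate at the charge of the ash run (at the point where two percent of the Z have become X) (one fixed amount of X, the same in the runs compared)
- the exponent of [J] in the starting rate at the charge of the ash run (at the point where two percent of the Z have become X)
- X in the birch run at 8.9 min, as a share of the Z charged

- Overall: Z + J -> X.
- Constant volume, constant temperature.
- Bound and free are read together.
- An order is taken over about fifteen percent of the charge, up and down.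

The J gap of the ash run is 24.6%: the share of the J charge not found as X at the last reading. The birch run charges Z and J equally, so its X share and its gap add up to the whole.

Two chemists dispute birch. The first holds a scale-free view: “Near-first-order overall kinetics suggest fractional conversion barely depends on scale”. The gap should then stay near that of ash. The forecast is this side's number: 0.7 for the Z exponent, 0.3 for the J exponent and 72% for birch. Its birch gap is 28.0%.

The second holds a pair view. One Z meets one J, so at equal charges and at one time the ratio of X share to gap scales with the charge. Ash gives a ratio of 3.07. Birch has 0.600 of that charge, so its ratio is 1.84. Its gap is then 35.2%, and X is 64.8%.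

The second chemist also points to the maple run. Its gap is 14.4%. Over the last interval its X rises by a read 5.95 × 10⁻⁴ M min⁻¹, slower than the 0.00160 M min⁻¹ of ash, though maple is charged with more Z.

The flask gives 69.7% for birch, with exponents of 0.61 in [Z] and 0.32 in [J]. The forecast's Z exponent is higher than that; its J exponent and birch share stand within their margins. The forecast lies 2.3 percentage points from the birch value, closer than the pair number at 4.9 points. So the pair view loses.

    Z ⇌ E (0.3510 min⁻¹, 0.07380 min⁻¹)
    E + J → X (58.02 L mol⁻¹ min⁻¹)
    2 J ⇌ J2, settled at all times (19.70 L mol⁻¹)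
    J → Ja (0.1260 min⁻¹)

The pair view keeps its booking of J in the maple run, where J is the limiting reagent, charged at 0.0500 M against 0.0750 M of Z. The birch gap is 30.3%, above the 24.6% of ash. It counts free J, the J held in J2, and Ja. The birch run without the reaction of J to Ja gives 82.2% X, so its gap is 17.8%. The reaction of J to Ja costs birch 13 points of X, which is 41% of what is missing.

(The runs come from a simulation for substances that don't exist; the scatter is artificial.)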